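(Readings and results were computed with made-up constants; the scatter is artificial.)

all flasks: substrate 0.050 M

|  | partner | remark | time |
|---|---|---|---|
| south-west | 0.024 M | run made earlier |  |
| north-east | 0.037 M | run made earlier |  |
| east | 0.070 M | run made earlier |  |
| Saturday's | 0.0200 M |  | 25 min |
| Wednesday's | 0.0400 M |  | 25 min |
| Sunday's | 0.0800 M |  | 25 min |

| run | time / min | target / % | substrate / % |
|---|---|---|---|
| south-west | 2.00 | 11.9 | 88.0 |
| south-west | 4.00 | 20.5 | 78.9 |
| south-west | 8.00 | 32.7 | 65.9 |
| south-west | 12.0 | 39.8 | 58.7 |
| south-west | 25.0 | 44.5 | 53.6 |
| north-east | 2.00 | 14.4 | 85.2 |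
| north-east | 6.00 | 33.6 | 64.7 |
| north-east | 12.0 | 49.0 | 47.9 |
| north-east | 20.0 | 57.9 | 36.8 |
| north-east | 25.0 | 60.4 | 33.0 |
| east | 2.00 | 19.6 | 79.7 |
| east | 6.00 | 41.7 | 53.1 |
| east | 12.0 | 56.1 | 31.5 |
| east | 20.0 | 61.9 | 18.0 |
| east | 25.0 | 63.7 | 13.3 |

(standard deviation of a reading: 0.3 percentage points)

- "hardly changes" means that all values lie within two and a half points (for a concentration: within two and a half percent of the largest)

1. amount of target at the end, in percent of the substrate charged for Saturday's, Wednesday's, Sunday's, in this order
2. the course of these numbers from the first flask to the last (falls, then rises / hardly changes / rises, then falls / falls all the way / rises all the way)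

The south-west run ended with 1.90% of the substrate charged in neither column. Target plus 2 times that gap comes to 48.3%, against a charge ratio c_partner/c_substrate of 48.0%. The north-east run repeats this: its gap of 6.60% gives 73.6% against 74.0%. So the readings count one partner per target and two per missing unit.

For Saturday's the ratio is 40.0%, the partner ceiling: the turnovers of partner that a flask's charge can pay for, in percent of the substrate charged. Partner is the limiting reagent there, and the south-west share of target in its ceiling puts Saturday's target at 37.1%.

Now the question turned round: what would make the row rise all the way? The gap divided by the squared ceiling reads 0.121 in the north-east run and 0.117 in the east run; the south-west run reads lower, at 0.0825, so this rough rule is used for the two flasks nearest those first two runs. Wednesday's ceiling of 80.0% then carries a gap of 7.51%, so target reaches 65.0% if partner is used up. Sunday's ceiling of 160% carries 30.0%, and its target is what substrate and gap leave. To pass that figure, Sunday's would need substrate under 4.98%, less than the 13.3% of the east run. With the east run's substrate, Sunday's target reckons at 56.7%. Sunday's is charged with more partner than the east run, so this is a low estimate, but this reckoning commits to a row that rises, then falls.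

The forecast says 37%, 62.5%, 61.5%, rises, then falls, with a Wednesday's value lower than this reckoning's and a Sunday's value higher, and adds: “The last two are close, so the final fall is uncertain.”

The flasks give 37.9%, 62.5%, 60.0%: rises, then falls.

    substrate + partner → target, rate k1*[substrate]*[partner]^0.5 (k = 0.448 M⁻⁰·⁵ min⁻¹)
    partner + target → over-reaction product (k = 0.658 M⁻¹ min⁻¹)

In Saturday's, both steps ran while partner lasted, with 4.97% of its charge left at 12.5 min and 0% at 25.0 min, and target stood at 37.9% under its ceiling of 40.0%, the same at 250 min. In Wednesday's, both steps brought partner down to 4.22% of its charge at 25.0 min, with target plus 2 times over-reaction product at 76.6% against the ceiling of 80.0%, while in Sunday's both still ran with 26.2% of the partner charge left, over-reaction product at 29.0% and substrate at 11.0%.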